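**Plan** (tetralin numbering: C1 bears the pendant aryl ring C, C2 the ester, C3 the CH2OH, C4 is CH2; ring A is the fused benzo ring, ring B the saturated ring)
1. Retrosynthetic cuts, in order: the C1–C2 bond of ring B; a second ester put on C2 to make it a malonate carbon; the C2–C3 bond (malonate to an allyl unit); the C4a–C4 bond (allyl to ring A); the C1–C1' bond (ring C to the aldehyde carbon of ring A).
2. Forward: the ring A aldehyde and the ring C Grignard reagent give the diarylmethane, the C4–C3 chain is grown on ring A, malonate is joined at C3, and ring B, the only ring made, closes last.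
3. Enabling feature: ring C has a free OH para to C1, so two-electron oxidation makes C1 the exocyclic carbon of a para-quinone methide, electrophilic towards the malonate carbon C2; ring A keeps O7 as a benzyl ether and cannot be oxidised in this way.
4. Stereochemistry: C3 from ligand-controlled iridium allylic alkylation; C1 from C3 during ring closure (1,3-cis); C2 by thermodynamic protonation after one ester is removed (trans to both neighbours).

Key step: step 12

Assumption: the (Sa,Sc,Sc) enantiomer of the O,O'-(1,1'-binaphthalene-2,2'-diyl) N,N-bis(1-phenylethyl)phosphoramidite is taken to deliver malonate to the allyl face that gives (R)-12; if the sense of induction is the opposite, the mirror-image ligand is used and nothing else changes.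

**Step 1**
Reactants: 1 isovanillin (3-hydroxy-4-methoxybenzaldehyde)
Product: 2 3-(benzyloxy)-4-methoxybenzaldehyde
Conditions: BnBr, K2CO3, DMF, rt
Reagents that add atoms: benzyl bromide, BrCc1ccccc1
Why: Williamson etherification of the phenoxide; the benzyl ether masks O7 of ring A until the last step and keeps ring A from forming a quinone methide in step 12.

**Step 2**
Reactants: 2 3-(benzyloxy)-4-methoxybenzaldehyde
Product: 3 5-(benzyloxy)-2-bromo-4-methoxybenzaldehyde
Conditions: Br2, NaOAc, AcOH, rt
Reagents that add atoms: bromine, BrBr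
Why: Electrophilic aromatic bromination should go para to the benzyloxy group and ortho to the formyl group, as with veratraldehyde, because the 4-methoxy group is engaged in conjugation with the aldehyde, and acetate buffers the HBr that could cleave the benzyl ether.

**Step 3**
Reactants: 4 4-bromo-2-methoxyphenol
Product: 5 (4-bromo-2-methoxyphenoxy)triisopropylsilane
Conditions: TIPSCl, imidazole, DMF, rt
Reagents that add atoms: chlorotriisopropylsilane, CC(C)[Si](Cl)(C(C)C)C(C)C
Why: Imidazole-promoted O-silylation; the bulky aryl silyl ether should survive Grignard formation, acid, palladium, ruthenium and iridium catalysis, and is later removed by fluoride without touching the benzyl ethers.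

**Step 4**
Reactants: 5 (4-bromo-2-methoxyphenoxy)triisopropylsilane; 3 5-(benzyloxy)-2-bromo-4-methoxybenzaldehyde
Product: 7 [5-(benzyloxy)-2-bromo-4-methoxyphenyl][3-methoxy-4-(triisopropylsilyloxy)phenyl]methanol (racemic), via arylmagnesium bromide 6 (not isolated)
Conditions: Mg, THF, 50 °C; then 3, THF, 0 °C; aq. NH4Cl
Reagents that add atoms: none
Why: Grignard addition to the aldehyde forms the C1–C1' bond, the aryl bromide of 3 does not exchange with an arylmagnesium halide at 0 °C, and the carbinol center needs no control because it is removed in step 5.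

**Step 5**
Reactants: 7 the diarylmethanol
Product: 8 {4-[5-(benzyloxy)-2-bromo-4-methoxybenzyl]-2-methoxyphenoxy}triisopropylsilane
Conditions: Et3SiH, TFA, CH2Cl2, 0 °C
Reagents that add atoms: none
Why: Ionic hydrogenation: the electron-rich diarylmethanol ionises easily to a benzhydryl cation that is reduced by the silane, while the aryl bromide, benzyl ether and aryl silyl ether are inert.

**Step 6**
Reactants: 8 the bromo diarylmethane
Product: 9 {4-[2-allyl-5-(benzyloxy)-4-methoxybenzyl]-2-methoxyphenoxy}triisopropylsilane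
Conditions: allylSnBu3, Pd(PPh3)4 (5 mol%), toluene, 110 °C
Reagents that add atoms: allyltributylstannane, C=CC[Sn](CCCC)(CCCC)CCCC
Why: Stille coupling (oxidative addition of the aryl bromide to zerovalent palladium, allyl transfer from tin, reductive elimination) forms the C4a–C4 bond under fluoride-free, base-free conditions that keep the silyl ether.

**Step 7**
Reactants: 9 the allylarene
Product: 10 (2E)-4-{4-(benzyloxy)-5-methoxy-2-[3-methoxy-4-(triisopropylsilyloxy)benzyl]phenyl}but-2-en-1-yl methyl carbonate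
Conditions: allyl methyl carbonate (4 equiv), second-generation Grubbs catalyst (5 mol%), CH2Cl2, 40 °C
Reagents that add atoms: allyl methyl carbonate, C=CCOC(=O)OC
Why: Olefin cross-metathesis of two terminal alkenes with the cheap partner in excess should give the (E)-allylic carbonate under thermodynamic control with loss of ethene.

**Step 8**
Reactants: 10 the (E)-allylic methyl carbonate; 11 dimethyl malonate
Product: 12 dimethyl 2-[(2R)-1-{4-(benzyloxy)-5-methoxy-2-[3-methoxy-4-(triisopropylsilyloxy)benzyl]phenyl}but-3-en-2-yl]malonate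
Conditions: [Ir(cod)Cl]2 (2 mol%), (Sa,Sc,Sc)-phosphoramidite (4 mol%), 1,5,7-triazabicyclo[4.4.0]dec-5-ene (8 mol%), THF, rt; then 10, 11 (1.5 equiv), THF, rt
Reagents that add atoms: none
Why: Iridium-catalysed asymmetric allylic alkylation: the cyclometalated iridium–phosphoramidite complex ionises the carbonate, the methoxide set free deprotonates the malonate, and attack at the substituted allyl terminus on the ligand-dictated face forms C2–C3 and sets C3 as (R) in 12 (the (S)-C3 of later compounds once vinyl has become CH2OBn).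

**Step 9**
Reactants: 12 the branched vinyl malonate
Product: 13 dimethyl 2-[(2S)-1-{4-(benzyloxy)-5-methoxy-2-[3-methoxy-4-(triisopropylsilyloxy)benzyl]phenyl}-3-oxopropan-2-yl]malonate
Conditions: O3, CH2Cl2/MeOH, −78 °C (Sudan Red 7B end point); then PPh3, −78 °C to rt
Reagents that add atoms: ozone, [O-][O+]=O
Why: Ozonolysis with reductive work-up cleaves the terminal alkene much faster than the alkoxyarenes when the ozone dose is limited by the indicator, and the crude aldehyde is used at once so that C3, now alpha to the formyl group, is not epimerised.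

**Step 10**
Reactants: 13 the aldehyde
Product: 14 dimethyl 2-[(2S)-1-(benzyloxy)-3-{4-(benzyloxy)-5-methoxy-2-[3-methoxy-4-(triisopropylsilyloxy)benzyl]phenyl}propan-2-yl]malonate
Conditions: BnOSiMe3, Et3SiH, TMSOTf (10 mol%), CH2Cl2, −78 to −20 °C
Reagents that add atoms: (benzyloxy)trimethylsilane, C[Si](C)(C)OCc1ccccc1
Why: Reductive etherification (silyl acetal, oxocarbenium ion, hydride transfer from the silane) turns the aldehyde directly into the benzyl ether, so the gamma-hydroxy malonate that would lactonise is never formed and C3 is not touched.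

**Step 11**
Reactants: 14 the silyl-protected malonate
Product: 15 dimethyl 2-[(2S)-1-(benzyloxy)-3-{4-(benzyloxy)-2-(4-hydroxy-3-methoxybenzyl)-5-methoxyphenyl}propan-2-yl]malonate
Conditions: TBAF, AcOH, THF, 0 °C
Reagents that add atoms: none
Why: Fluoride-mediated desilylation of the aryl silyl ether, buffered with acetic acid so that neither the phenoxide nor the malonate anion persists, frees only the ring C phenol.

**Step 12**
Reactants: 15 the phenolic malonate
Product: 17 dimethyl (1R,3S)-7-(benzyloxy)-3-[(benzyloxy)methyl]-1-(4-hydroxy-3-methoxyphenyl)-6-methoxy-3,4-dihydronaphthalene-2,2(1H)-dicarboxylate, via para-quinone methide 16 (not isolated)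
Conditions: Ag2O (2.5 equiv), CH2Cl2, rt, dark; filtration; then Cs2CO3 (0.2 equiv), CH2Cl2, 0 °C
Reagents that add atoms: none
Why: Ag2O removes two electrons and two protons from the only free phenol (ring C, OH para to C1) to give para-quinone methide 16 with C1 as its exocyclic carbon, and catalytic carbonate then forms the malonate anion at C2, which adds to C1 in a 1,6 (vinylogous Michael) sense and restores ring C as a phenol. The closest known reaction type is the base-mediated 1,6-conjugate addition of malonates to para-quinone methides made by Ag2O oxidation of 4-benzylphenols, here run intramolecularly. Ring B closes in a 6-exo-trig mode by forming C1–C2, the reacting C1=C1' bond lying outside the new ring. C1 is the only new stereocenter and is controlled by C3: in the half-chair transition state the benzyloxymethyl group on C3 sits pseudo-equatorial and the quinoid ring on C1 should take the pseudo-equatorial site, away from the axial hydrogen on C3, which gives the 1,3-cis (1R,3S) diester. The step needs site-selective oxidation, secured because O7 of ring A is a benzyl ether and the malonate C–H is not oxidised by Ag2O, and 1,3-cis selectivity at C1, secured by the C3 substituent. Because the adduct can re-open only through its phenoxide, the base is kept catalytic and the temperature low, and a minor C1 epimer can be separated and returned to the same conditions.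

**Step 13**
Reactants: 17 the phenolic tetralin diester
Product: 18 dimethyl (1R,3S)-7-(benzyloxy)-1-[4-(benzyloxy)-3-methoxyphenyl]-3-[(benzyloxy)methyl]-6-methoxy-3,4-dihydronaphthalene-2,2(1H)-dicarboxylate
Conditions: BnBr, K2CO3, DMF, 0 °C to rt
Reagents that add atoms: benzyl bromide, BrCc1ccccc1
Why: Williamson etherification caps the phenol (C2 has no acidic hydrogen, so only O-alkylation is possible), which prevents O-methylation of the phenol and phenoxide-driven re-opening of ring B under the hot conditions of step 14 and fixes C1.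

**Step 14**
Reactants: 18 the tribenzyl diester
Product: 19 methyl (1R,2S,3S)-7-(benzyloxy)-1-[4-(benzyloxy)-3-methoxyphenyl]-3-[(benzyloxy)methyl]-6-methoxy-1,2,3,4-tetrahydronaphthalene-2-carboxylate
Conditions: LiCl, H2O, DMSO, 160 °C; then NaOMe (cat.), MeOH, rt
Reagents that add atoms: none
Why: Krapcho demethoxycarbonylation (chloride attacks one ester methyl group, CO2 is lost, the ester enolate is protonated), and methoxide equilibration should then leave the remaining ester pseudo-equatorial, trans to both the C1 aryl group and the C3 side chain, which sets C2 as (S) under thermodynamic control.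

**Step 15**
Reactants: 19 the tribenzyl mono-ester
Product: 20 methyl (1R,2S,3S)-7-hydroxy-1-(4-hydroxy-3-methoxyphenyl)-3-(hydroxymethyl)-6-methoxy-1,2,3,4-tetrahydronaphthalene-2-carboxylate
Conditions: H2 (1 atm), Pd/C, EtOAc/MeOH, rt
Reagents that add atoms: none
Why: Catalytic hydrogenolysis removes the three benzyl ethers under neutral conditions, which should avoid both lactonisation of the gamma-hydroxy ester and epimerisation at C2, while the doubly benzylic C1–C bonds are not cleaved.

**Compound list**
1 | isovanillin (3-hydroxy-4-methoxybenzaldehyde) | COc1ccc(C=O)cc1O | starting material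
2 | 3-(benzyloxy)-4-methoxybenzaldehyde | COc1ccc(C=O)cc1OCc1ccccc1 | intermediate
3 | 5-(benzyloxy)-2-bromo-4-methoxybenzaldehyde | COc1cc(Br)c(C=O)cc1OCc1ccccc1 | intermediate
4 | 4-bromo-2-methoxyphenol | COc1cc(Br)ccc1O | starting material
5 | (4-bromo-2-methoxyphenoxy)triisopropylsilane | COc1cc(Br)ccc1O[Si](C(C)C)(C(C)C)C(C)C | intermediate
6 | [3-methoxy-4-(triisopropylsilyloxy)phenyl]magnesium bromide | COc1cc([Mg]Br)ccc1O[Si](C(C)C)(C(C)C)C(C)C | intermediate
7 | [5-(benzyloxy)-2-bromo-4-methoxyphenyl][3-methoxy-4-(triisopropylsilyloxy)phenyl]methanol (racemic) | COc1cc(Br)c(cc1OCc1ccccc1)C(O)c1ccc(O[Si](C(C)C)(C(C)C)C(C)C)c(OC)c1 | intermediate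
8 | {4-[5-(benzyloxy)-2-bromo-4-methoxybenzyl]-2-methoxyphenoxy}triisopropylsilane | COc1cc(Br)c(cc1OCc1ccccc1)Cc1ccc(O[Si](C(C)C)(C(C)C)C(C)C)c(OC)c1 | intermediate
9 | {4-[2-allyl-5-(benzyloxy)-4-methoxybenzyl]-2-methoxyphenoxy}triisopropylsilane | COc1cc(CC=C)c(cc1OCc1ccccc1)Cc1ccc(O[Si](C(C)C)(C(C)C)C(C)C)c(OC)c1 | intermediate
10 | (2E)-4-{4-(benzyloxy)-5-methoxy-2-[3-methoxy-4-(triisopropylsilyloxy)benzyl]phenyl}but-2-en-1-yl methyl carbonate | COC(=O)OC/C=C/Cc1cc(OC)c(OCc2ccccc2)cc1Cc1ccc(O[Si](C(C)C)(C(C)C)C(C)C)c(OC)c1 | intermediate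
11 | dimethyl malonate | COC(=O)CC(=O)OC | starting material
12 | dimethyl 2-[(2R)-1-{4-(benzyloxy)-5-methoxy-2-[3-methoxy-4-(triisopropylsilyloxy)benzyl]phenyl}but-3-en-2-yl]malonate | COC(=O)C(C(=O)OC)[C@@H](C=C)Cc1cc(OC)c(OCc2ccccc2)cc1Cc1ccc(O[Si](C(C)C)(C(C)C)C(C)C)c(OC)c1 | intermediate
13 | dimethyl 2-[(2S)-1-{4-(benzyloxy)-5-methoxy-2-[3-methoxy-4-(triisopropylsilyloxy)benzyl]phenyl}-3-oxopropan-2-yl]malonate | COC(=O)C(C(=O)OC)[C@@H](C=O)Cc1cc(OC)c(OCc2ccccc2)cc1Cc1ccc(O[Si](C(C)C)(C(C)C)C(C)C)c(OC)c1 | intermediate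
14 | dimethyl 2-[(2S)-1-(benzyloxy)-3-{4-(benzyloxy)-5-methoxy-2-[3-methoxy-4-(triisopropylsilyloxy)benzyl]phenyl}propan-2-yl]malonate | COC(=O)C(C(=O)OC)[C@@H](COCc1ccccc1)Cc1cc(OC)c(OCc2ccccc2)cc1Cc1ccc(O[Si](C(C)C)(C(C)C)C(C)C)c(OC)c1 | intermediate
15 | dimethyl 2-[(2S)-1-(benzyloxy)-3-{4-(benzyloxy)-2-(4-hydroxy-3-methoxybenzyl)-5-methoxyphenyl}propan-2-yl]malonate | COC(=O)C(C(=O)OC)[C@@H](COCc1ccccc1)Cc1cc(OC)c(OCc2ccccc2)cc1Cc1ccc(O)c(OC)c1 | intermediate
16 | dimethyl 2-[(2S)-1-(benzyloxy)-3-{4-(benzyloxy)-5-methoxy-2-[(3-methoxy-4-oxocyclohexa-2,5-dien-1-ylidene)methyl]phenyl}propan-2-yl]malonate (para-quinone methide, mixture of exocyclic alkene isomers) | COC(=O)C(C(=O)OC)[C@@H](COCc1ccccc1)Cc1cc(OC)c(OCc2ccccc2)cc1C=C1C=CC(=O)C(OC)=C1 | intermediate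
17 | dimethyl (1R,3S)-7-(benzyloxy)-3-[(benzyloxy)methyl]-1-(4-hydroxy-3-methoxyphenyl)-6-methoxy-3,4-dihydronaphthalene-2,2(1H)-dicarboxylate | COC(=O)C1(C(=O)OC)[C@@H](COCc2ccccc2)Cc2cc(OC)c(OCc3ccccc3)cc2[C@H]1c1ccc(O)c(OC)c1 | intermediate
18 | dimethyl (1R,3S)-7-(benzyloxy)-1-[4-(benzyloxy)-3-methoxyphenyl]-3-[(benzyloxy)methyl]-6-methoxy-3,4-dihydronaphthalene-2,2(1H)-dicarboxylate | COC(=O)C1(C(=O)OC)[C@@H](COCc2ccccc2)Cc2cc(OC)c(OCc3ccccc3)cc2[C@H]1c1ccc(OCc2ccccc2)c(OC)c1 | intermediate
19 | methyl (1R,2S,3S)-7-(benzyloxy)-1-[4-(benzyloxy)-3-methoxyphenyl]-3-[(benzyloxy)methyl]-6-methoxy-1,2,3,4-tetrahydronaphthalene-2-carboxylate | COC(=O)[C@@H]1[C@@H](COCc2ccccc2)Cc2cc(OC)c(OCc3ccccc3)cc2[C@H]1c1ccc(OCc2ccccc2)c(OC)c1 | intermediate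
20 | methyl (1R,2S,3S)-7-hydroxy-1-(4-hydroxy-3-methoxyphenyl)-3-(hydroxymethyl)-6-methoxy-1,2,3,4-tetrahydronaphthalene-2-carboxylate | COC(=O)[C@@H]1[C@@H](CO)Cc2cc(OC)c(O)cc2[C@H]1c1ccc(O)c(OC)c1 | target

**Step count**
Total: 15 steps. Longest linear sequence: 14 steps (steps 1, 2 and 4–15 from isovanillin); step 3 is the one-step side branch.

**Steps most likely to fail**

Step 12. What may go wrong: weak 1,3-induction at C1, because the geminal diester on C2 flanks C1 on both sides and a pseudo-axial aryl group is only mildly penalised in a tetralin; and phenoxyl radical coupling competing with quinone methide formation. Fallback: remove the extra ester before ring closure, so that C2 carries a hydrogen and the same C1–C2 bond can form through an all-equatorial chair. Setting out from 14, Krapcho demethoxycarbonylation (LiCl, H2O, DMSO, 150 °C) would give methyl (3S)-4-(benzyloxy)-3-{4-(benzyloxy)-5-methoxy-2-[3-methoxy-4-(triisopropylsilyloxy)benzyl]benzyl}butanoate F1. TBAF/AcOH would free the phenol to give methyl (3S)-4-(benzyloxy)-3-[4-(benzyloxy)-2-(4-hydroxy-3-methoxybenzyl)-5-methoxybenzyl]butanoate F2. Ag2O in CH2Cl2 would give the corresponding para-quinone methide F3, and after filtration LiHMDS (THF, −78 °C) would form the ester enolate, which should close to methyl (1R,2S,3S)-7-(benzyloxy)-3-[(benzyloxy)methyl]-1-(4-hydroxy-3-methoxyphenyl)-6-methoxy-1,2,3,4-tetrahydronaphthalene-2-carboxylate F4 (C2 settled trans with catalytic NaOMe in MeOH if needed). Hydrogenolysis of the two benzyl ethers of F4 (H2, Pd/C) returns to the route at 20.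

Step 8. What may go wrong: loss of branched regioselectivity or of enantiocontrol at an allyl terminus that carries a bulky ortho-substituted arylmethyl group. Fallback: take C3 from the chiral pool and transfer it stereospecifically. Setting out from 8, magnesium insertion would give {4-(benzyloxy)-5-methoxy-2-[3-methoxy-4-(triisopropylsilyloxy)benzyl]phenyl}magnesium bromide F5. F5 would open (R)-epichlorohydrin at its unsubstituted carbon (CuI cat., THF, −40 to 0 °C) to give (2R)-1-chloro-3-{4-(benzyloxy)-5-methoxy-2-[3-methoxy-4-(triisopropylsilyloxy)benzyl]phenyl}propan-2-ol F6. Excess Me3S+ I−/n-BuLi (epoxide closure, then sulfonium methylide opening and elimination) would give (2R)-1-{4-(benzyloxy)-5-methoxy-2-[3-methoxy-4-(triisopropylsilyloxy)benzyl]phenyl}but-3-en-2-ol F7. ClCO2Me/pyridine would give (2R)-1-{4-(benzyloxy)-5-methoxy-2-[3-methoxy-4-(triisopropylsilyloxy)benzyl]phenyl}but-3-en-2-yl methyl carbonate F8. Rhodium-catalysed allylic alkylation (RhCl(PPh3)3, P(OMe)3, NaCH(CO2Me)2, THF, 30 °C), which is known to substitute secondary allylic carbonates at the branched carbon with net retention, returns to the route at 12.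

Step 10. What may go wrong: capture of the substrate-derived oxocarbenium ion by a neighbouring ester carbonyl (lactone formation) or by ring A, or epimerisation at C3 through enolisation of the aldehyde. Fallback: move the oxocarbenium ion from the substrate onto benzaldehyde. Setting out from 13, neutral hydrosilylation (Et3SiH, RhCl(PPh3)3 cat., toluene, rt) would give dimethyl 2-[(2S)-1-{4-(benzyloxy)-5-methoxy-2-[3-methoxy-4-(triisopropylsilyloxy)benzyl]phenyl}-3-(triethylsilyloxy)propan-2-yl]malonate F9 without a free alcohol. Reductive etherification of this silyl ether with benzaldehyde (PhCHO, Et3SiH, FeCl3 cat., MeNO2/CH2Cl2, 0 °C) returns to the route at 14.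

**Further compounds**
F1 | step 12 | methyl (3S)-4-(benzyloxy)-3-{4-(benzyloxy)-5-methoxy-2-[3-methoxy-4-(triisopropylsilyloxy)benzyl]benzyl}butanoate | COC(=O)C[C@@H](COCc1ccccc1)Cc1cc(OC)c(OCc2ccccc2)cc1Cc1ccc(O[Si](C(C)C)(C(C)C)C(C)C)c(OC)c1
F2 | step 12 | methyl (3S)-4-(benzyloxy)-3-[4-(benzyloxy)-2-(4-hydroxy-3-methoxybenzyl)-5-methoxybenzyl]butanoate | COC(=O)C[C@@H](COCc1ccccc1)Cc1cc(OC)c(OCc2ccccc2)cc1Cc1ccc(O)c(OC)c1
F3 | step 12 | methyl (3S)-4-(benzyloxy)-3-{4-(benzyloxy)-5-methoxy-2-[(3-methoxy-4-oxocyclohexa-2,5-dien-1-ylidene)methyl]benzyl}butanoate | COC(=O)C[C@@H](COCc1ccccc1)Cc1cc(OC)c(OCc2ccccc2)cc1C=C1C=CC(=O)C(OC)=C1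
F4 | step 12 | methyl (1R,2S,3S)-7-(benzyloxy)-3-[(benzyloxy)methyl]-1-(4-hydroxy-3-methoxyphenyl)-6-methoxy-1,2,3,4-tetrahydronaphthalene-2-carboxylate | COC(=O)[C@@H]1[C@@H](COCc2ccccc2)Cc2cc(OC)c(OCc3ccccc3)cc2[C@H]1c1ccc(O)c(OC)c1
F5 | step 8 | {4-(benzyloxy)-5-methoxy-2-[3-methoxy-4-(triisopropylsilyloxy)benzyl]phenyl}magnesium bromide | COc1cc([Mg]Br)c(cc1OCc1ccccc1)Cc1ccc(O[Si](C(C)C)(C(C)C)C(C)C)c(OC)c1
F6 | step 8 | (2R)-1-chloro-3-{4-(benzyloxy)-5-methoxy-2-[3-methoxy-4-(triisopropylsilyloxy)benzyl]phenyl}propan-2-ol | O[C@@H](CCl)Cc1cc(OC)c(OCc2ccccc2)cc1Cc1ccc(O[Si](C(C)C)(C(C)C)C(C)C)c(OC)c1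
F7 | step 8 | (2R)-1-{4-(benzyloxy)-5-methoxy-2-[3-methoxy-4-(triisopropylsilyloxy)benzyl]phenyl}but-3-en-2-ol | O[C@@H](C=C)Cc1cc(OC)c(OCc2ccccc2)cc1Cc1ccc(O[Si](C(C)C)(C(C)C)C(C)C)c(OC)c1
F8 | step 8 | (2R)-1-{4-(benzyloxy)-5-methoxy-2-[3-methoxy-4-(triisopropylsilyloxy)benzyl]phenyl}but-3-en-2-yl methyl carbonate | COC(=O)O[C@@H](C=C)Cc1cc(OC)c(OCc2ccccc2)cc1Cc1ccc(O[Si](C(C)C)(C(C)C)C(C)C)c(OC)c1
F9 | step 10 | dimethyl 2-[(2S)-1-{4-(benzyloxy)-5-methoxy-2-[3-methoxy-4-(triisopropylsilyloxy)benzyl]phenyl}-3-(triethylsilyloxy)propan-2-yl]malonate | COC(=O)C(C(=O)OC)[C@@H](CO[Si](CC)(CC)CC)Cc1cc(OC)c(OCc2ccccc2)cc1Cc1ccc(O[Si](C(C)C)(C(C)C)C(C)C)c(OC)c1
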